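**Plan**

- Locants: cyclohexadiene C1 = CH carrying the heptenyl chain, C2 and C4 = methyl-bearing sp2 carbons, C3 and C5 = CH, C6 = quaternary carbon (Me, pyranone); side chain C7(Me)=C8–C9(Me)–C10(=O)Et.
- Retrosynthesis: C10 ketone from its silyl ether; C2=C3 from a β-benzoyloxy sulfone (C3 carbonyl and C2 sulfone as helpers); cut C1–C2, so that the cyclohexenone becomes the oxygen-to-carbon isomer of a 6-alkylidene-2H-pyran whose ring oxygen holds the place of C2; pyran from an unsaturated δ-lactone (C4=C5 by ring-closing metathesis); cut C6–C5 (allylation of a pyranone side-chain dianion); pyranone ring and C1–C6 bond from an aldol adduct of the side-chain enal.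
- Enabling feature: C1 is allylic to the C7=C8 alkene, so a C1–O bond ionises to a π-allyl, and C2 is the α-carbon of a latent C3 carbonyl; the ring oxygen of a pyran built on C3–C4=C5–C6–C1 can therefore be exchanged for C2.
- Forward order: side-chain enal, aldol, pyranone ring, quaternary C6, lactone ring, alkylidene pyran, carbocycle, cyclohexadiene, ketone.
- Stereochemistry: C9 from crotylboration; the C1 carbinol from an Evans syn aldol; C6 from alkoxide-directed dianion allylation; C1 kept by double inversion at palladium; C7=C8 (E) from cross-metathesis.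

Key step: step 16

Remarks on the chemistry: TBS = tert-butyldimethylsilyl, TES = triethylsilyl. The silyloxy carbon of the side chain is oxidised in the last step, so its configuration (R, from the syn crotylation) is immaterial. Compounds 12–15 are carried as mixtures of epimers at the methine carbon that becomes C6, which is deprotonated in step 11. The antipode of the crotylborane named in step 1 is the one expected to give the (4R) centre.

Step 1
Reactants: 1 propanal; 2 cis-but-2-ene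
Product: 3 (3R,4R)-4-methylhex-5-en-3-ol
Conditions: KOt-Bu, n-BuLi, THF, −78 to −45 °C; (−)-Ipc2BOMe, −78 °C; BF3·OEt2; 1, −78 °C; then NaOH, H2O2
Reagents that add atoms: none
Why: Brown crotylboration through a chair transition state, in which the (Z)-crotyl unit gives the syn adduct and the isopinocampheyl groups select the aldehyde face, should set C9 (R) together with the immaterial carbinol centre.

Step 2
Reactants: 3 (3R,4R)-4-methylhex-5-en-3-ol
Product: 4 TBS ether of 3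
Conditions: TBSCl, imidazole, DMF, rt
Reagents that add atoms: tert-butyldimethylsilyl chloride, CC(C)(C)[Si](C)(C)Cl
Why: Standard silylation of a secondary alcohol; the ether is kept until step 19.

Step 3
Reactants: 4 TBS ether of 3; 5 methacrolein
Product: 6 (2E,4R,5R)-5-(TBSO)-2,4-dimethylhept-2-enal
Conditions: 5 (excess), second-generation Grubbs catalyst (5 mol %), CH2Cl2, 40 °C
Reagents that add atoms: none
Why: Cross-metathesis of a monosubstituted alkene with excess methacrolein should give the trisubstituted enal, E under thermodynamic control, which fixes the C7=C8 geometry.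

Step 4
Reactants: 6 (2E,4R,5R)-5-(TBSO)-2,4-dimethylhept-2-enal; 7 (S)-4-benzyl-3-propionyloxazolidin-2-one
Product: 8 (4S)-4-benzyl-3-[(2S,3S,4E,6R,7R)-7-(TBSO)-3-hydroxy-2,4,6-trimethylnon-4-enoyl]oxazolidin-2-one
Conditions: 7, Bu2BOTf, Et3N, CH2Cl2, −78 to 0 °C; 6, −78 to 0 °C; pH 7 buffer, MeOH, H2O2
Reagents that add atoms: none
Why: Evans syn aldol, in which the (Z)-boron enolate reacts through a chair transition state on the face opposite the benzyl group, should set the carbinol that becomes C1 (the α-methyl centre is erased later).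

Step 5
Reactants: 8 Evans aldol adduct
Product: 9 (2S,3S,4E,6R,7R)-7-(TBSO)-3-hydroxy-N-methoxy-N,2,4,6-tetramethylnon-4-enamide
Conditions: MeNHOMe·HCl, Me3Al, CH2Cl2, −20 °C to rt
Reagents that add atoms: N,O-dimethylhydroxylamine hydrochloride, CNOC.Cl
Why: Aluminium amide aminolysis of the β-hydroxy imide gives the Weinreb amide and frees the auxiliary.

Step 6
Reactants: 9 Weinreb amide
Product: 10 TES ether of 9
Conditions: TESCl, imidazole, CH2Cl2, 0 °C
Reagents that add atoms: triethylsilyl chloride, CC[Si](CC)(CC)Cl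
Why: Silylation; TES is chosen so that it can be removed in step 10 beside the TBS ether.

Step 7
Reactants: 10 TES ether of 9; 11 methyl 2-methyl-3-oxopentanoate
Product: 12 methyl (7S,8E,10R,11R)-11-(TBSO)-2,4,6,8,10-pentamethyl-3,5-dioxo-7-(TESO)tridec-8-enoate (epimers at C2, C4, C6)
Conditions: 11, NaH then n-BuLi, THF, 0 °C; 10, −78 to 0 °C
Reagents that add atoms: none
Why: Acylation of the γ-carbon of the β-keto ester dianion by the Weinreb amide (stable chelate, no over-addition) should give the β,δ-diketo ester.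

Step 8
Reactants: 12 β,δ-diketo ester
Product: 13 4-hydroxy-3,5-dimethyl-6-[(3S,4E,6R,7R)-7-(TBSO)-4,6-dimethyl-3-(TESO)non-4-en-2-yl]-2H-pyran-2-one
Conditions: DBU, toluene, 60 °C
Reagents that add atoms: none
Why: Base-induced enol-lactonisation of the diketo ester forms the 4-hydroxy-2-pyranone ring, and the two methine centres between the carbonyls become sp2.

Step 9
Reactants: 13 hydroxy-2-pyranone
Product: 14 2-methoxy-3,5-dimethyl-6-[(3S,4E,6R,7R)-7-(TBSO)-4,6-dimethyl-3-(TESO)non-4-en-2-yl]-4H-pyran-4-one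
Conditions: MeOSO2F, CH2Cl2, rt; aq. NaHCO3
Reagents that add atoms: methyl fluorosulfonate, COS(=O)(=O)F
Why: Hard O-methylation at the lactone carbonyl oxygen of the vinylogous acid should give the 2-methoxy-4-pyranone.

Step 10
Reactants: 14 methoxypyranone TES ether
Product: 15 2-[(3S,4E,6R,7R)-7-(TBSO)-3-hydroxy-4,6-dimethylnon-4-en-2-yl]-6-methoxy-3,5-dimethyl-4H-pyran-4-one
Conditions: HF·pyridine, pyridine, THF, 0 °C
Reagents that add atoms: none
Why: Selective cleavage of the more labile TES ether.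

Step 11
Reactants: 15 hydroxyalkyl pyranone
Product: 16 2-[(4R,5R,6E,8R,9R)-9-(TBSO)-5-hydroxy-4,6,8-trimethylundeca-1,6-dien-4-yl]-6-methoxy-3,5-dimethyl-4H-pyran-4-one
Conditions: LDA (2.3 equiv), THF, −78 °C; allyl bromide, −78 to −40 °C
Reagents that add atoms: allyl bromide, C=CCBr
Why: Alkylation of the pyranone side-chain dianion, modelled on the Fráter–Seebach alkylation, in which lithium bridges the alkoxide and the pyranone ring oxygen and allyl bromide enters anti to the alkenyl group of the carbinol, should set quaternary C6 from either epimer of 15.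

Step 12
Reactants: 16 quaternary homoallylic alcohol
Product: 17 methacrylate ester of 16
Conditions: methacryloyl chloride, Et3N, DMAP, CH2Cl2, 0 °C to rt
Reagents that add atoms: methacryloyl chloride, CC(=C)C(Cl)=O
Why: Acylation of the hindered secondary alcohol with DMAP catalysis; it also masks the allylic alcohol before step 13.

Step 13
Reactants: 17 methacrylate ester of 16
Product: 18 (2E,4R,5R,6E,8R,9R)-9-(TBSO)-4-(6-methoxy-3,5-dimethyl-4-oxo-4H-pyran-2-yl)-4,6,8-trimethylundeca-2,6-dien-5-yl 2-methylprop-2-enoate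
Conditions: RuHCl(CO)(PPh3)3 (5 mol %), toluene, 80 °C
Reagents that add atoms: none
Why: Ruthenium hydride addition–elimination moves the terminal allyl double bond to the internal propenyl position, placing an alkene carbon (C5) on C6; the propenyl geometry does not matter.

Step 14
Reactants: 18 propenyl methacrylate
Product: 19 (5R,6R)-6-[(2E,4R,5R)-5-(TBSO)-4-methylhept-2-en-2-yl]-5-(6-methoxy-3,5-dimethyl-4-oxo-4H-pyran-2-yl)-3,5-dimethyl-5,6-dihydro-2H-pyran-2-one
Conditions: second-generation Grubbs catalyst (10 mol %), toluene, 100 °C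
Reagents that add atoms: none
Why: Ring-closing metathesis between the propenyl group and the methacrylate should give the six-membered lactone, whose ring forces the C4=C5 geometry (C6 cis to C3) needed in step 16.

Step 15
Reactants: 19 unsaturated δ-lactone
Product: 21 (2R,3R)-2-[(2E,4R,5R)-5-(TBSO)-4-methylhept-2-en-2-yl]-3-(6-methoxy-3,5-dimethyl-4-oxo-4H-pyran-2-yl)-3,5-dimethyl-6-[1-(phenylsulfonyl)ethylidene]-3,6-dihydro-2H-pyran, via lactol 20 (not isolated)
Conditions: EtSO2Ph, n-BuLi (2.2 equiv each), THF, −78 °C; 19; aq. NH4Cl; then PPTS, 4 Å molecular sieves, toluene, 60 °C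
Reagents that add atoms: ethyl phenyl sulfone, CCS(=O)(=O)c1ccccc1
Why: 1,2-Addition of the α-sulfonyl carbanion to the lactone carbonyl (the β-carbon is neopentyl, and the second equivalent deprotonates the β-keto sulfone), then acid-catalysed dehydration of the lactol, should give the cyclic enol ether.

Step 16
Reactants: 21 sulfonylethylidene pyran
Product: 22 (4R,5R)-5-[(2E,4R,5R)-5-(TBSO)-4-methylhept-2-en-2-yl]-4-(6-methoxy-3,5-dimethyl-4-oxo-4H-pyran-2-yl)-2,4,6-trimethyl-6-(phenylsulfonyl)cyclohex-2-en-1-one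
Conditions: Pd(PPh3)4 (10 mol %), 1,2-bis(diphenylphosphino)ethane, DMSO, 80 °C
Reagents that add atoms: none
Why: Zerovalent palladium ionises the allylic C1–O bond of the pyran anti to the metal, the oxygen leaving as the sulfone-stabilised dienolate, and the α-carbon of this enolate (C2) recloses on the allyl terminus C1; O-alkylation only regenerates 21, so the carbocycle is the sink. The closest known reaction type is the palladium-catalysed 1,3 oxygen-to-carbon alkyl shift of 2-alkylidene oxacycles that carry an alkenyl group on the ring C–O carbon, an intramolecular Tsuji–Trost alkylation. The six-membered ring closes in the 6-exo mode at the proximal allyl terminus, the allyl unit staying outside the ring, against 8-endo closure at C8. C1 is formed with overall retention (inversion on ionisation, inversion on attack of the soft enolate opposite to palladium), so it keeps the configuration set in step 4 and the side chain comes out cis to the pyranone; C2 forms as a mixture that does not matter because it becomes sp2 in step 18. The step needs C- over O-alkylation, proximal over distal attack, and capture faster than syn–anti isomerisation of the allyl unit (which would give the Z alkene with the epimeric C1). Reversible O-alkylation, ring size and the E (syn,syn) allyl geometry should secure these.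

Step 17
Reactants: 22 β-keto sulfone
Product: 24 benzoate of the C3 alcohol, via allylic alcohol 23 (not isolated)
Conditions: NaBH4, CeCl3·7H2O, MeOH, −40 °C; then BzCl, DMAP, pyridine, CH2Cl2, 0 °C
Reagents that add atoms: benzoyl chloride, O=C(Cl)c1ccccc1
Why: Luche 1,2-reduction of the enone followed by benzoylation gives the β-benzoyloxy sulfone; the new carbinol configuration is immaterial.

Step 18
Reactants: 24 β-benzoyloxy sulfone
Product: 25 2-{(1R,6S)-6-[(2E,4R,5R)-5-(TBSO)-4-methylhept-2-en-2-yl]-1,3,5-trimethylcyclohexa-2,4-dien-1-yl}-6-methoxy-3,5-dimethyl-4H-pyran-4-one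
Conditions: SmI2, HMPA, THF, −78 °C
Reagents that add atoms: none
Why: Julia–Lythgoe reductive elimination, in which electron transfer cleaves the C–S bond and the carbanion expels benzoate, should form the C2=C3 double bond (cis by the ring) and so the cyclohexa-1,3-diene.

Step 19
Reactants: 25 TBS-protected diene
Product: 26 2-{(1R,6S)-6-[(2E,4R,5R)-5-hydroxy-4-methylhept-2-en-2-yl]-1,3,5-trimethylcyclohexa-2,4-dien-1-yl}-6-methoxy-3,5-dimethyl-4H-pyran-4-one
Conditions: TBAF, THF, 0 °C to rt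
Reagents that add atoms: none
Why: Fluoride cleavage of the silyl ether.

Step 20
Reactants: 26 secondary alcohol
Product: 27 2-methoxy-3,5-dimethyl-6-{(1R,6S)-1,3,5-trimethyl-6-[(2E,4R)-4-methyl-5-oxohept-2-en-2-yl]cyclohexa-2,4-dien-1-yl}-4H-pyran-4-one (target)
Conditions: Dess–Martin periodinane, NaHCO3, CH2Cl2, 0 °C
Reagents that add atoms: none
Why: Dess–Martin oxidation under buffered, non-basic conditions should give the β,γ-unsaturated ketone without epimerisation at C9 or migration of the alkene.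

**Compound list**

1 | propanal | CCC=O | starting material
2 | cis-but-2-ene | C/C=C\C | starting material
3 | (3R,4R)-4-methylhex-5-en-3-ol | CC[C@@H](O)[C@H](C)C=C | intermediate
4 | tert-butyl{[(3R,4R)-4-methylhex-5-en-3-yl]oxy}dimethylsilane | CC[C@@H](O[Si](C)(C)C(C)(C)C)[C@H](C)C=C | intermediate
5 | methacrolein (2-methylprop-2-enal) | CC(=C)C=O | starting material
6 | (2E,4R,5R)-5-(TBSO)-2,4-dimethylhept-2-enal | CC[C@@H](O[Si](C)(C)C(C)(C)C)[C@H](C)/C=C(\C)C=O | intermediate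
7 | (S)-4-benzyl-3-propionyloxazolidin-2-one | CCC(=O)N1[C@@H](Cc2ccccc2)COC1=O | starting material
8 | (4S)-4-benzyl-3-[(2S,3S,4E,6R,7R)-7-(TBSO)-3-hydroxy-2,4,6-trimethylnon-4-enoyl]oxazolidin-2-one | CC[C@@H](O[Si](C)(C)C(C)(C)C)[C@H](C)/C=C(\C)[C@@H](O)[C@H](C)C(=O)N1[C@@H](Cc2ccccc2)COC1=O | intermediate
9 | (2S,3S,4E,6R,7R)-7-(TBSO)-3-hydroxy-N-methoxy-N,2,4,6-tetramethylnon-4-enamide | CC[C@@H](O[Si](C)(C)C(C)(C)C)[C@H](C)/C=C(\C)[C@@H](O)[C@H](C)C(=O)N(C)OC | intermediate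
10 | (2S,3S,4E,6R,7R)-7-(TBSO)-N-methoxy-N,2,4,6-tetramethyl-3-(TESO)non-4-enamide | CC[C@@H](O[Si](C)(C)C(C)(C)C)[C@H](C)/C=C(\C)[C@@H](O[Si](CC)(CC)CC)[C@H](C)C(=O)N(C)OC | intermediate
11 | methyl 2-methyl-3-oxopentanoate | CCC(=O)C(C)C(=O)OC | starting material
12 | methyl (7S,8E,10R,11R)-11-(TBSO)-2,4,6,8,10-pentamethyl-3,5-dioxo-7-(TESO)tridec-8-enoate (epimers at C2, C4, C6) | CC[C@@H](O[Si](C)(C)C(C)(C)C)[C@H](C)/C=C(\C)[C@@H](O[Si](CC)(CC)CC)C(C)C(=O)C(C)C(=O)C(C)C(=O)OC | intermediate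
13 | 4-hydroxy-3,5-dimethyl-6-[(3S,4E,6R,7R)-7-(TBSO)-4,6-dimethyl-3-(TESO)non-4-en-2-yl]-2H-pyran-2-one (epimers at C2 of the chain) | CC[C@@H](O[Si](C)(C)C(C)(C)C)[C@H](C)/C=C(\C)[C@@H](O[Si](CC)(CC)CC)C(C)C1=C(C)C(O)=C(C)C(=O)O1 | intermediate
14 | 2-methoxy-3,5-dimethyl-6-[(3S,4E,6R,7R)-7-(TBSO)-4,6-dimethyl-3-(TESO)non-4-en-2-yl]-4H-pyran-4-one (epimers at C2 of the chain) | CC[C@@H](O[Si](C)(C)C(C)(C)C)[C@H](C)/C=C(\C)[C@@H](O[Si](CC)(CC)CC)C(C)c1oc(OC)c(C)c(=O)c1C | intermediate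
15 | 2-[(3S,4E,6R,7R)-7-(TBSO)-3-hydroxy-4,6-dimethylnon-4-en-2-yl]-6-methoxy-3,5-dimethyl-4H-pyran-4-one (epimers at C2 of the chain) | CC[C@@H](O[Si](C)(C)C(C)(C)C)[C@H](C)/C=C(\C)[C@@H](O)C(C)c1oc(OC)c(C)c(=O)c1C | intermediate
16 | 2-[(4R,5R,6E,8R,9R)-9-(TBSO)-5-hydroxy-4,6,8-trimethylundeca-1,6-dien-4-yl]-6-methoxy-3,5-dimethyl-4H-pyran-4-one | CC[C@@H](O[Si](C)(C)C(C)(C)C)[C@H](C)/C=C(\C)[C@@H](O)[C@@](C)(CC=C)c1oc(OC)c(C)c(=O)c1C | intermediate
17 | (4R,5R,6E,8R,9R)-9-(TBSO)-4-(6-methoxy-3,5-dimethyl-4-oxo-4H-pyran-2-yl)-4,6,8-trimethylundeca-1,6-dien-5-yl 2-methylprop-2-enoate | CC[C@@H](O[Si](C)(C)C(C)(C)C)[C@H](C)/C=C(\C)[C@@H](OC(=O)C(C)=C)[C@@](C)(CC=C)c1oc(OC)c(C)c(=O)c1C | intermediate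
18 | (2E,4R,5R,6E,8R,9R)-9-(TBSO)-4-(6-methoxy-3,5-dimethyl-4-oxo-4H-pyran-2-yl)-4,6,8-trimethylundeca-2,6-dien-5-yl 2-methylprop-2-enoate | CC[C@@H](O[Si](C)(C)C(C)(C)C)[C@H](C)/C=C(\C)[C@@H](OC(=O)C(C)=C)[C@@](C)(/C=C/C)c1oc(OC)c(C)c(=O)c1C | intermediate
19 | (5R,6R)-6-[(2E,4R,5R)-5-(TBSO)-4-methylhept-2-en-2-yl]-5-(6-methoxy-3,5-dimethyl-4-oxo-4H-pyran-2-yl)-3,5-dimethyl-5,6-dihydro-2H-pyran-2-one | CC[C@@H](O[Si](C)(C)C(C)(C)C)[C@H](C)/C=C(\C)[C@H]1OC(=O)C(C)=C[C@@]1(C)c1oc(OC)c(C)c(=O)c1C | intermediate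
20 | lactol: (5R,6R)-2-hydroxy analogue of 19 carrying a 1-(phenylsulfonyl)ethyl group at C2 (mixture at C2 and the sulfonyl carbon) | CC[C@@H](O[Si](C)(C)C(C)(C)C)[C@H](C)/C=C(\C)[C@H]1OC(O)(C(C)S(=O)(=O)c2ccccc2)C(C)=C[C@@]1(C)c1oc(OC)c(C)c(=O)c1C | intermediate
21 | (2R,3R)-2-[(2E,4R,5R)-5-(TBSO)-4-methylhept-2-en-2-yl]-3-(6-methoxy-3,5-dimethyl-4-oxo-4H-pyran-2-yl)-3,5-dimethyl-6-[1-(phenylsulfonyl)ethylidene]-3,6-dihydro-2H-pyran (exocyclic alkene geometry immaterial) | CC[C@@H](O[Si](C)(C)C(C)(C)C)[C@H](C)/C=C(\C)[C@H]1OC(=C(C)S(=O)(=O)c2ccccc2)C(C)=C[C@@]1(C)c1oc(OC)c(C)c(=O)c1C | intermediate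
22 | (4R,5R)-5-[(2E,4R,5R)-5-(TBSO)-4-methylhept-2-en-2-yl]-4-(6-methoxy-3,5-dimethyl-4-oxo-4H-pyran-2-yl)-2,4,6-trimethyl-6-(phenylsulfonyl)cyclohex-2-en-1-one (mixture at C6) | CC[C@@H](O[Si](C)(C)C(C)(C)C)[C@H](C)/C=C(\C)[C@H]1C(C)(S(=O)(=O)c2ccccc2)C(=O)C(C)=C[C@@]1(C)c1oc(OC)c(C)c(=O)c1C | intermediate
23 | cyclohex-2-en-1-ol from 1,2-reduction of 22 (mixture at C1 and C6) | CC[C@@H](O[Si](C)(C)C(C)(C)C)[C@H](C)/C=C(\C)[C@H]1C(C)(S(=O)(=O)c2ccccc2)C(O)C(C)=C[C@@]1(C)c1oc(OC)c(C)c(=O)c1C | intermediate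
24 | benzoate of 23 | CC[C@@H](O[Si](C)(C)C(C)(C)C)[C@H](C)/C=C(\C)[C@H]1C(C)(S(=O)(=O)c2ccccc2)C(OC(=O)c2ccccc2)C(C)=C[C@@]1(C)c1oc(OC)c(C)c(=O)c1C | intermediate
25 | 2-{(1R,6S)-6-[(2E,4R,5R)-5-(TBSO)-4-methylhept-2-en-2-yl]-1,3,5-trimethylcyclohexa-2,4-dien-1-yl}-6-methoxy-3,5-dimethyl-4H-pyran-4-one | CC[C@@H](O[Si](C)(C)C(C)(C)C)[C@H](C)/C=C(\C)[C@H]1C(C)=CC(C)=C[C@@]1(C)c1oc(OC)c(C)c(=O)c1C | intermediate
26 | 2-{(1R,6S)-6-[(2E,4R,5R)-5-hydroxy-4-methylhept-2-en-2-yl]-1,3,5-trimethylcyclohexa-2,4-dien-1-yl}-6-methoxy-3,5-dimethyl-4H-pyran-4-one | CC[C@@H](O)[C@H](C)/C=C(\C)[C@H]1C(C)=CC(C)=C[C@@]1(C)c1oc(OC)c(C)c(=O)c1C | intermediate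
27 | 2-methoxy-3,5-dimethyl-6-{(1R,6S)-1,3,5-trimethyl-6-[(2E,4R)-4-methyl-5-oxohept-2-en-2-yl]cyclohexa-2,4-dien-1-yl}-4H-pyran-4-one | CCC(=O)[C@H](C)/C=C(\C)[C@H]1C(C)=CC(C)=C[C@@]1(C)c1oc(OC)c(C)c(=O)c1C | target

**Step count and risks**

Total step count: 20. Longest linear sequence: 20 steps (from 1 and 2 to 27).

Steps most likely to fail:

Step 11. The dianion alkylation may lose chelation control, giving poor or reversed facial selectivity at C6, or the alkoxide may undergo retro-aldol cleavage. Fallback, setting out from 8 and coming back at 16: the quaternary centre is made at the β-hydroxy ester stage, where alkoxide-directed dianion alkylation is established, and the pyranone is built afterwards. NaOMe in MeOH should give methyl ester F1; LDA (2 equiv) and allyl bromide the α-allylated ester F2; TESOTf and 2,6-lutidine the silyl ether F3; DIBAL-H at −78 °C the aldehyde F4; aldol addition of the dianion of 11 the δ-hydroxy β-keto ester F5; Dess–Martin oxidation the diketo ester F6; DBU the hydroxypyranone F7; MeOSO2F the methoxypyranone F8; HF·pyridine then returns to 16.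

Step 16. Ionisation of the hindered allylic ether may be slow, or the zwitterion may be lost by β-hydride elimination to a diene or closed at the distal terminus. Fallback, setting out from 19 and coming back at 25: an open-chain Tsuji–Trost cyclisation with the less hindered ketone enolate. EtLi at −78 °C should give the (Z)-hydroxy enone F9 (in equilibrium with its lactol); ClCO2Me, pyridine and DMAP the allylic carbonate F10; LiHMDS at −78 °C then Pd(PPh3)4 the cyclohexenone F11 by the same double inversion; KHMDS and PhNTf2 the dienyl triflate F12; Pd(OAc)2, PPh3, HCO2H and Et3N then give 25.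

Step 14. The catalyst may fail to engage two hindered alkenes (a propenyl group on a quaternary carbon and a 1,1-disubstituted acrylate), leading to non-productive metathesis or oligomers. Fallback, setting out from 15 and coming back at 19: the lactone is closed by an intramolecular Horner–Wadsworth–Emmons reaction. LDA (2.3 equiv) then 4-methoxybenzyl chloromethyl ether should give the quaternary ether F13; 2-(diethoxyphosphoryl)propanoic acid, DCC and DMAP the phosphonate ester F14; DDQ the primary alcohol F15; Dess–Martin oxidation the aldehyde F16; LiCl and DBU in MeCN then close the ring to 19.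

**Further compounds**

F1 | step 11 | methyl (2S,3S,4E,6R,7R)-7-(TBSO)-3-hydroxy-2,4,6-trimethylnon-4-enoate | CC[C@@H](O[Si](C)(C)C(C)(C)C)[C@H](C)/C=C(\C)[C@@H](O)[C@H](C)C(=O)OC
F2 | step 11 | methyl (2R,3R,4E,6R,7R)-2-allyl-7-(TBSO)-3-hydroxy-2,4,6-trimethylnon-4-enoate | CC[C@@H](O[Si](C)(C)C(C)(C)C)[C@H](C)/C=C(\C)[C@@H](O)[C@@](C)(CC=C)C(=O)OC
F3 | step 11 | TES ether of F2 | CC[C@@H](O[Si](C)(C)C(C)(C)C)[C@H](C)/C=C(\C)[C@@H](O[Si](CC)(CC)CC)[C@@](C)(CC=C)C(=O)OC
F4 | step 11 | aldehyde from F3 (2-allyl-7-(TBSO)-2,4,6-trimethyl-3-(TESO)non-4-enal) | CC[C@@H](O[Si](C)(C)C(C)(C)C)[C@H](C)/C=C(\C)[C@@H](O[Si](CC)(CC)CC)[C@@](C)(CC=C)C=O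
F5 | step 11 | δ-hydroxy β-keto ester from F4 and the dianion of 11 (epimer mixture) | CC[C@@H](O[Si](C)(C)C(C)(C)C)[C@H](C)/C=C(\C)[C@@H](O[Si](CC)(CC)CC)[C@@](C)(CC=C)C(O)C(C)C(=O)C(C)C(=O)OC
F6 | step 11 | β,δ-diketo ester with quaternary C6 (epimer mixture) | CC[C@@H](O[Si](C)(C)C(C)(C)C)[C@H](C)/C=C(\C)[C@@H](O[Si](CC)(CC)CC)[C@@](C)(CC=C)C(=O)C(C)C(=O)C(C)C(=O)OC
F7 | step 11 | 4-hydroxy-2-pyranone with quaternary C6 | CC[C@@H](O[Si](C)(C)C(C)(C)C)[C@H](C)/C=C(\C)[C@@H](O[Si](CC)(CC)CC)[C@@](C)(CC=C)C1=C(C)C(O)=C(C)C(=O)O1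
F8 | step 11 | TES ether of 16 | CC[C@@H](O[Si](C)(C)C(C)(C)C)[C@H](C)/C=C(\C)[C@@H](O[Si](CC)(CC)CC)[C@@](C)(CC=C)c1oc(OC)c(C)c(=O)c1C
F9 | step 16 | (Z)-hydroxy enone from 19 and EtLi | CC[C@@H](O[Si](C)(C)C(C)(C)C)[C@H](C)/C=C(\C)[C@@H](O)[C@@](C)(/C=C(/C)C(=O)CC)c1oc(OC)c(C)c(=O)c1C
F10 | step 16 | methyl carbonate of F9 | CC[C@@H](O[Si](C)(C)C(C)(C)C)[C@H](C)/C=C(\C)[C@@H](OC(=O)OC)[C@@](C)(/C=C(/C)C(=O)CC)c1oc(OC)c(C)c(=O)c1C
F11 | step 16 | (4R,5R)-5-alkenyl-4-pyranonyl-2,4,6-trimethylcyclohex-2-en-1-one (mixture at C6) | CC[C@@H](O[Si](C)(C)C(C)(C)C)[C@H](C)/C=C(\C)[C@H]1C(C)C(=O)C(C)=C[C@@]1(C)c1oc(OC)c(C)c(=O)c1C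
F12 | step 16 | cyclohexa-1,3-dienyl triflate from F11 | CC[C@@H](O[Si](C)(C)C(C)(C)C)[C@H](C)/C=C(\C)[C@H]1C(C)=C(OS(=O)(=O)C(F)(F)F)C(C)=C[C@@]1(C)c1oc(OC)c(C)c(=O)c1C
F13 | step 14 | quaternary (4-methoxybenzyloxy)methyl analogue of 16 | CC[C@@H](O[Si](C)(C)C(C)(C)C)[C@H](C)/C=C(\C)[C@@H](O)[C@@](C)(COCc1ccc(OC)cc1)c1oc(OC)c(C)c(=O)c1C
F14 | step 14 | 2-(diethoxyphosphoryl)propanoate ester of F13 | CC[C@@H](O[Si](C)(C)C(C)(C)C)[C@H](C)/C=C(\C)[C@@H](OC(=O)C(C)P(=O)(OCC)OCC)[C@@](C)(COCc1ccc(OC)cc1)c1oc(OC)c(C)c(=O)c1C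
F15 | step 14 | primary alcohol from F14 | CC[C@@H](O[Si](C)(C)C(C)(C)C)[C@H](C)/C=C(\C)[C@@H](OC(=O)C(C)P(=O)(OCC)OCC)[C@@](C)(CO)c1oc(OC)c(C)c(=O)c1C
F16 | step 14 | aldehyde from F15 | CC[C@@H](O[Si](C)(C)C(C)(C)C)[C@H](C)/C=C(\C)[C@@H](OC(=O)C(C)P(=O)(OCC)OCC)[C@@](C)(C=O)c1oc(OC)c(C)c(=O)c1C
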